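The oxolane is numbered O1, C2 (3,4-dimethoxyphenyl), C3 (CH2OH), C4 (guaiacylmethyl), C5 (CH2). It is the only ring built and is built last: O1–C2 forms when the C5 hydroxyl of an open-chain triol captures the C2 benzylic cation, which the dimethoxyphenyl ring stabilises.
Enabling feature: the chain C5–C4–C3–CH2OH is a 2,3-disubstituted butane-1,4-diol, that is, a fully reduced butenolide. Raising C5 to a lactone carbonyl makes C4 an enolate carbon and C3 a Michael terminus, and the CH2OH carbon becomes the acetal carbon that carries an l-menthyl auxiliary.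
Key disconnection: C4 to the benzylic CH2 of the guaiacyl ring, by SN2 attack of that lactone enolate on an O-benzyl vanillyl bromide. The enolate is generated in the same flask by 1,4-addition of a lithiated veratraldehyde dithioacetal (C2–C3 bond), so one operation assembles the whole skeleton and sets both C3 and C4.
The trans pair on the temporary lactone ring becomes the 3,4-cis pair of the oxolane after the ring switch (LiAlH4 opening, acid closure). The C2 aryl group then settles trans to C3, and debenzylation ends the route.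

Key step: step 3

Assumption: (5R)-5-(l-menthyloxy)furan-2(5H)-one and 4-(benzyloxy)-3-methoxybenzyl alcohol are taken as catalogue chemicals. The benzylic carbinol made in step 5 is carried on as an epimer mixture because step 6 erases that centre.

Step 1
Reactants: 1 3,4-dimethoxybenzaldehyde (veratraldehyde)
Product: 2 4-[bis(phenylsulfanyl)methyl]-1,2-dimethoxybenzene
Conditions: PhSH (2.1 equiv), BF3·OEt2 (10 mol%), CH2Cl2, 0 °C to rt
Reagents that add atoms: thiophenol, Sc1ccccc1
Why: Lewis-acid-catalysed dithioacetalisation of an aromatic aldehyde is routine and turns the formyl carbon, the future C2, into an acidic C–H for umpolung; no stereocentre is formed.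

Step 2
Reactants: 3 [4-(benzyloxy)-3-methoxyphenyl]methanol
Product: 4 1-(benzyloxy)-4-(bromomethyl)-2-methoxybenzene
Conditions: PBr3 (0.4 equiv), Et2O, 0 °C
Reagents that add atoms: phosphorus tribromide, BrP(Br)Br
Why: Bromination of a primary benzylic alcohol with PBr3 (SN2 on the phosphite ester) is reliable, and the electron-rich bromide should be used directly after a short filtration because it ionises easily; no stereocentre is formed.

Step 3
Reactants: 2 4-[bis(phenylsulfanyl)methyl]-1,2-dimethoxybenzene; 5 (5R)-5-[(1R,2S,5R)-menthyloxy]furan-2(5H)-one; 4 1-(benzyloxy)-4-(bromomethyl)-2-methoxybenzene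
Product: 8 (3R,4R,5R)-3-[4-(benzyloxy)-3-methoxybenzyl]-4-[(3,4-dimethoxyphenyl)bis(phenylsulfanyl)methyl]-5-[(1R,2S,5R)-menthyloxy]oxolan-2-one, via lithiated dithioacetal 6 (not isolated), via lithium enolate 7 (not isolated)
Conditions: 2, n-BuLi (1.05 equiv), THF, −78 °C; then 5, THF, −78 °C; then 4, DMPU (4 equiv), −78 °C to rt; aq NH4Cl
Reagents that add atoms: none
Why: n-BuLi deprotonates 2 to the sulfur-stabilised carbanion 6, 6 adds 1,4 to butenolide 5 to give lithium enolate 7, and 7 displaces bromide from 4 by SN2 C-alkylation, which makes the bond between the lactone alpha carbon (future oxolane C4) and the guaiacyl benzylic CH2. The closest known reaction type is the tandem conjugate addition–enolate alkylation (three-component coupling) of lithiated aryl dithioacetals, 5-alkoxybutenolides and benzylic bromides used for dibenzylbutyrolactone lignans. No ring is closed; the lactone ring of 5 is carried through as a temporary ring that relays the stereochemistry. The first new stereocentre (lactone C4, future oxolane C3) is controlled by the C5 menthyloxy group, which shields one face so that 6 enters anti to it, and the second (lactone C3, future oxolane C4) by the very large aryl-bis(phenylsulfanyl)methyl group just installed, so that 4 enters anti to it and the 3,4-trans-4,5-trans lactone should result. The step needs 1,4- over 1,2-addition, secured by the soft, bulky, delocalised carbanion whose 1,2-addition is reversible, C- over O-alkylation, secured by the soft benzylic bromide and the lithium enolate in THF/DMPU, and mono-alkylation, secured by the burial of the remaining alpha hydrogen of 8 between two substituents.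

Step 4
Reactants: 8 (3R,4R,5R)-3-[4-(benzyloxy)-3-methoxybenzyl]-4-[(3,4-dimethoxyphenyl)bis(phenylsulfanyl)methyl]-5-[(1R,2S,5R)-menthyloxy]oxolan-2-one
Product: 9 (3R,4R,5R)-3-[4-(benzyloxy)-3-methoxybenzyl]-4-(3,4-dimethoxybenzoyl)-5-[(1R,2S,5R)-menthyloxy]oxolan-2-one
Conditions: HgO (2 equiv), BF3·OEt2 (promoter), aq THF, rt
Reagents that add atoms: water, O
Why: Thiophile-assisted hydrolysis of a dithioacetal by divalent mercury should unmask the aryl ketone while leaving the lactone, benzyl ether and methyl ethers alone, the all-trans array at the enolisable carbon being the thermodynamic one, and any partial loss of the menthyl acetal would be harmless because step 5 takes that carbon to CH2OH in any case.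

Step 5
Reactants: 9 (3R,4R,5R)-3-[4-(benzyloxy)-3-methoxybenzyl]-4-(3,4-dimethoxybenzoyl)-5-[(1R,2S,5R)-menthyloxy]oxolan-2-one
Product: 10 (2R,3R)-2-[4-(benzyloxy)-3-methoxybenzyl]-3-[(3,4-dimethoxyphenyl)(hydroxy)methyl]butane-1,4-diol (both carbinol epimers)
Conditions: LiAlH4 (5 equiv), THF, 0 °C (9 added to the hydride), then rt; careful H2O quench, filtration
Reagents that add atoms: none
Why: Exhaustive LiAlH4 reduction should take the lactone carbonyl and, after expulsion of menthoxide, the acetal carbon to the two CH2OH groups and the ketone to the benzylic carbinol, which opens the temporary ring and releases the auxiliary; the new carbinol centre forms unselectively, which is irrelevant because step 6 erases it, and the two backbone stereocentres stay untouched because reduction outruns enolisation under inverse addition.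

Step 6
Reactants: 10 (2R,3R)-2-[4-(benzyloxy)-3-methoxybenzyl]-3-[(3,4-dimethoxyphenyl)(hydroxy)methyl]butane-1,4-diol
Product: 11 {(2S,3R,4R)-4-[4-(benzyloxy)-3-methoxybenzyl]-2-(3,4-dimethoxyphenyl)oxolan-3-yl}methanol
Conditions: camphor-10-sulfonic acid (CSA, 10 mol%), CH2Cl2, 0 °C to rt; Et3N quench
Reagents that add atoms: none
Why: Acid-catalysed SN1 cyclodehydration: the carbinol ionises readily because of the 3,4-dimethoxyphenyl ring and only the CH2OH on the benzyl-bearing carbon can close a five-membered ring (5-exo-tet, the other one would give an oxetane), while C2 is set by the substrate, the aryl group taking the face opposite to the cis-disposed C3 and C4 substituents, which is the kinetic and, the closure being reversible, also the thermodynamic outcome (2,3-trans).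

Step 7
Reactants: 11 {(2S,3R,4R)-4-[4-(benzyloxy)-3-methoxybenzyl]-2-(3,4-dimethoxyphenyl)oxolan-3-yl}methanol
Product: 12 4-{[(3R,4R,5S)-5-(3,4-dimethoxyphenyl)-4-(hydroxymethyl)oxolan-3-yl]methyl}-2-methoxyphenol (target)
Conditions: H2 (1 atm), 10% Pd/C, EtOAc, rt, stopped after one equivalent of H2
Reagents that add atoms: none
Why: Catalytic hydrogenolysis of a phenolic benzyl ether in a neutral solvent is much faster than cleavage of the benzylic C2–O1 bond of the oxolane, so stopping after uptake of one equivalent of H2 should give the free phenol with all three stereocentres intact.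

Compound list
1 | 3,4-dimethoxybenzaldehyde | COc1ccc(C=O)cc1OC | starting material
2 | 4-[bis(phenylsulfanyl)methyl]-1,2-dimethoxybenzene | COc1ccc(C(Sc2ccccc2)Sc2ccccc2)cc1OC | intermediate
3 | [4-(benzyloxy)-3-methoxyphenyl]methanol | COc1cc(CO)ccc1OCc1ccccc1 | starting material
4 | 1-(benzyloxy)-4-(bromomethyl)-2-methoxybenzene | COc1cc(CBr)ccc1OCc1ccccc1 | intermediate
5 | (5R)-5-[(1R,2S,5R)-menthyloxy]furan-2(5H)-one | O=C1O[C@@H](O[C@@H]2C[C@H](C)CC[C@H]2C(C)C)C=C1 | starting material
6 | [(3,4-dimethoxyphenyl)bis(phenylsulfanyl)methyl]lithium | [Li]C(Sc1ccccc1)(Sc1ccccc1)c1ccc(OC)c(OC)c1 | intermediate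
7 | lithium enolate of the (4R,5R) 4,5-trans Michael adduct | [Li]OC1=C[C@@H](C(Sc2ccccc2)(Sc2ccccc2)c2ccc(OC)c(OC)c2)[C@H](O[C@@H]2C[C@H](C)CC[C@H]2C(C)C)O1 | intermediate
8 | (3R,4R,5R)-3-[4-(benzyloxy)-3-methoxybenzyl]-4-[(3,4-dimethoxyphenyl)bis(phenylsulfanyl)methyl]-5-[(1R,2S,5R)-menthyloxy]oxolan-2-one | O=C1O[C@@H](O[C@@H]2C[C@H](C)CC[C@H]2C(C)C)[C@H](C(Sc2ccccc2)(Sc2ccccc2)c2ccc(OC)c(OC)c2)[C@H]1Cc1ccc(OCc2ccccc2)c(OC)c1 | intermediate
9 | (3R,4R,5R)-3-[4-(benzyloxy)-3-methoxybenzyl]-4-(3,4-dimethoxybenzoyl)-5-[(1R,2S,5R)-menthyloxy]oxolan-2-one | O=C1O[C@@H](O[C@@H]2C[C@H](C)CC[C@H]2C(C)C)[C@H](C(=O)c2ccc(OC)c(OC)c2)[C@H]1Cc1ccc(OCc2ccccc2)c(OC)c1 | intermediate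
10 | (2R,3R)-2-[4-(benzyloxy)-3-methoxybenzyl]-3-[(3,4-dimethoxyphenyl)(hydroxy)methyl]butane-1,4-diol, both carbinol epimers | COc1cc(C[C@@H](CO)[C@H](CO)C(O)c2ccc(OC)c(OC)c2)ccc1OCc1ccccc1 | intermediate
11 | {(2S,3R,4R)-4-[4-(benzyloxy)-3-methoxybenzyl]-2-(3,4-dimethoxyphenyl)oxolan-3-yl}methanol | COc1cc(C[C@H]2CO[C@H](c3ccc(OC)c(OC)c3)[C@H]2CO)ccc1OCc1ccccc1 | intermediate
12 | 4-{[(3R,4R,5S)-5-(3,4-dimethoxyphenyl)-4-(hydroxymethyl)oxolan-3-yl]methyl}-2-methoxyphenol | COc1cc(C[C@H]2CO[C@H](c3ccc(OC)c(OC)c3)[C@H]2CO)ccc1O | target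

Total step count: 7. Longest linear sequence: 6 steps (steps 1, 3, 4, 5, 6, 7; the branch through step 2 is equally long).

Steps most likely to fail

Step 3. On warming, proton transfer or retro-Michael fragmentation of the crowded enolate may outrun the slow SN2 step, and some 1,2-addition may compete. The fallback sets out from enolate 7, made from 2 and 5 as in step 3. The enolate is trapped at −78 °C with TMSCl as the silyl ketene acetal F1. This neutral nucleophile is then joined with bromide 4 in CH2Cl2 under ZnBr2 catalysis, a Lewis-acid-mediated SN1-type (Mukaiyama-type) alkylation. It draws on the easy ionisation of the 4-alkoxy-3-methoxybenzyl bromide and should again deliver the benzyl group anti to the large C4 substituent. The fallback comes back to the route at 8.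

Step 6. The product may re-ionise under the acid and be captured irreversibly in a Friedel–Crafts sense by the guaiacyl ring at the position para to its methoxy group, and facial selectivity at C2 may be incomplete. The fallback sets out from ketone 9, whose aroyl ring is deactivated. One equivalent of NBS in MeCN at 0 °C should therefore brominate only the guaiacyl ring at that para position, giving the bromoaryl keto lactone F2. LiAlH4 at 0 °C should give the bromo triol F3. CSA-catalysed closure, now with the Friedel–Crafts site blocked, should give the bromo oxolane F4. Hydrogenation over 10% Pd/C with NaOAc in EtOAc/MeOH removes bromine and benzyl together. The fallback comes back to the route at 12.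

Step 7. Over-reduction may occur, that is, hydrogenolysis of the benzylic C2–O1 bond of the oxolane alongside O-debenzylation. The fallback sets out from ketone 9, which holds no benzylic sp3 C–O bond other than the protecting group. Hydrogenolysis (H2, 10% Pd/C, EtOAc) at this stage should give the phenolic keto lactone F5. Excess LiAlH4 should give the phenolic triol F6. The CSA-catalysed cyclodehydration of step 6 then closes the oxolane on the free phenol. The fallback comes back to the route at 12.

Further compounds
F1 | step 3 | {[(4R,5R)-4-[(3,4-dimethoxyphenyl)bis(phenylsulfanyl)methyl]-5-[(1R,2S,5R)-menthyloxy]-4,5-dihydrofuran-2-yl]oxy}trimethylsilane | C[Si](C)(C)OC1=C[C@@H](C(Sc2ccccc2)(Sc2ccccc2)c2ccc(OC)c(OC)c2)[C@H](O[C@@H]2C[C@H](C)CC[C@H]2C(C)C)O1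
F2 | step 6 | (3R,4R,5R)-3-[4-(benzyloxy)-2-bromo-5-methoxybenzyl]-4-(3,4-dimethoxybenzoyl)-5-[(1R,2S,5R)-menthyloxy]oxolan-2-one | O=C1O[C@@H](O[C@@H]2C[C@H](C)CC[C@H]2C(C)C)[C@H](C(=O)c2ccc(OC)c(OC)c2)[C@H]1Cc1cc(OC)c(OCc2ccccc2)cc1Br
F3 | step 6 | (2R,3R)-2-[4-(benzyloxy)-2-bromo-5-methoxybenzyl]-3-[(3,4-dimethoxyphenyl)(hydroxy)methyl]butane-1,4-diol, both carbinol epimers | COc1cc(C[C@@H](CO)[C@H](CO)C(O)c2ccc(OC)c(OC)c2)c(Br)cc1OCc1ccccc1
F4 | step 6 | {(2S,3R,4R)-4-[4-(benzyloxy)-2-bromo-5-methoxybenzyl]-2-(3,4-dimethoxyphenyl)oxolan-3-yl}methanol | COc1cc(C[C@H]2CO[C@H](c3ccc(OC)c(OC)c3)[C@H]2CO)c(Br)cc1OCc1ccccc1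
F5 | step 7 | (3R,4R,5R)-4-(3,4-dimethoxybenzoyl)-3-(4-hydroxy-3-methoxybenzyl)-5-[(1R,2S,5R)-menthyloxy]oxolan-2-one | O=C1O[C@@H](O[C@@H]2C[C@H](C)CC[C@H]2C(C)C)[C@H](C(=O)c2ccc(OC)c(OC)c2)[C@H]1Cc1ccc(O)c(OC)c1
F6 | step 7 | (2R,3R)-2-[(3,4-dimethoxyphenyl)(hydroxy)methyl]-3-(4-hydroxy-3-methoxybenzyl)butane-1,4-diol, both carbinol epimers | COc1cc(C[C@@H](CO)[C@H](CO)C(O)c2ccc(OC)c(OC)c2)ccc1O
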